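**Plan**
- Retrosynthetic cuts, in order: the C2=C3 alkene with the C1 ester (Horner–Wadsworth–Emmons), then C6–CH3 and C7–C8 together, then C19–C20, C8=C9, C15–C16, the H–C10/Cl–C11 pair and C12–C13.
- The feature behind the central cut is the E-trisubstituted C6=C7 alkene with its C6 methyl, flanked by the disubstituted C4=C5 and C8=C9 alkenes: it is what syn methylmetalation of a terminal C6≡C7 alkyne leaves behind. The chain is acyclic there; the only ring (cyclohexane C1′–C6′) comes intact from the starting acid.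
- Forward: C9–C15 alkyne 14 and C16–C19 epoxide 20 are joined, the C13–C15 triol and the C8 iodide are installed, C20–C23 is added, then C3–C7 with the C6 methyl (step 26), last the cyclohexyl phosphonoacetate. No ring is formed anywhere.
- Stereochemistry: C12/C13 from an Evans syn aldol; C14/C15 from substrate-controlled osmylation of a Z alkene; C17/C18 from Sharpless epoxidation and invertive chloride opening; C19 from Cornforth-controlled addition to an α-chloro aldehyde; C1′ from (S)-cyclohex-3-enecarboxylic acid, C3′/C4′ by dihydroxylation. All alkene geometries arise from stereospecific reactions.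

Key step: step 26

Remark: locants C1–C23 follow the acyl chain from the ester carbonyl to the terminal methyl and C1′–C6′ the cyclohexane ring; PMB = 4-methoxybenzyl, TBS = tert-butyldimethylsilyl, TES = triethylsilyl, DMP = Dess–Martin periodinane, NMO = N-methylmorpholine N-oxide; compounds 1, 2, 15, 30, 35, 36, 40 and 44 are assumed to be commercial.

**Route**

Step 1
Reactants: 1 (4R)-4-benzyl-3-propanoyl-1,3-oxazolidin-2-one; 2 3-(trimethylsilyl)prop-2-ynal
Product: 4 (4R)-4-benzyl-3-[(2R,3R)-3-hydroxy-2-methyl-5-(trimethylsilyl)pent-4-ynoyl]-1,3-oxazolidin-2-one (C11–C15), via dibutylboron Z-enolate 3 (not isolated)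
Conditions: Bu2BOTf, Et3N, CH2Cl2, −78 → 0 °C; then 2, −78 → 0 °C; MeOH, pH 7 buffer, H2O2
Reagents that add atoms: none
Why: Evans syn aldol reaction; the Z boron enolate should react through a closed chair transition state on the face away from the benzyl group, setting C12 and C13 together in the syn (2R,3R) sense.

Step 2
Reactants: 4 aldol adduct
Product: 5 13-O-TBS ether of 4
Conditions: TBSOTf, 2,6-lutidine, CH2Cl2, −78 → 0 °C
Reagents that add atoms: tert-butyldimethylsilyl trifluoromethanesulfonate, CC(C)(C)[Si](C)(C)OS(=O)(=O)C(F)(F)F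
Why: Silyl triflate with a hindered pyridine base is the standard silylation of a β-hydroxy imide and should avoid retro-aldol cleavage.

Step 3
Reactants: 5 silylated imide
Product: 6 (2S,3R)-3-[(tert-butyldimethylsilyl)oxy]-2-methyl-5-(trimethylsilyl)pent-4-yn-1-ol
Conditions: LiBH4, MeOH (1 equiv), THF, 0 °C
Reagents that add atoms: none
Why: Reductive cleavage of the N-acyl oxazolidinone with LiBH4 should give the C11 primary alcohol and the recoverable auxiliary without touching the silyl ether or the silylalkyne.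

Step 4
Reactants: 6 primary alcohol
Product: 7 (2R,3R)-3-[(tert-butyldimethylsilyl)oxy]-2-methyl-5-(trimethylsilyl)pent-4-ynal
Conditions: DMP, CH2Cl2, 0 °C → rt; used crude
Reagents that add atoms: none
Why: Dess–Martin oxidation is near neutral, so the α-methyl aldehyde should form without epimerisation at C12.

Step 5
Reactants: 7 aldehyde
Product: 8 tert-butyl{[(3R,4S)-6,6-dibromo-4-methyl-1-(trimethylsilyl)hex-5-en-1-yn-3-yl]oxy}dimethylsilane
Conditions: CBr4, PPh3, CH2Cl2, 0 °C
Reagents that add atoms: carbon tetrabromide, BrC(Br)(Br)Br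
Why: First stage of the Corey–Fuchs homologation (Wittig-type reaction of Ph3P=CBr2) adds the C10 carbon under non-basic conditions.

Step 6
Reactants: 8 dibromoalkene
Product: 10 methyl (4S,5R)-5-[(tert-butyldimethylsilyl)oxy]-4-methyl-7-(trimethylsilyl)hepta-2,6-diynoate (C9–C15), via lithium acetylide 9 (not isolated)
Conditions: nBuLi (2.1 equiv), THF, −78 °C; then ClCO2Me, −78 → 0 °C
Reagents that add atoms: methyl chloroformate, COC(=O)Cl
Why: Second stage of the Corey–Fuchs sequence (Li–Br exchange, 1,2-shift, deprotonation) should give the C10 acetylide, which is acylated in the same flask to add C9.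

Step 7
Reactants: 10 ynoate
Product: 11 methyl (2Z,4R,5R)-5-[(tert-butyldimethylsilyl)oxy]-3-chloro-4-methyl-7-(trimethylsilyl)hept-2-en-6-ynoate
Conditions: LiCl, AcOH, MeCN, 80 °C
Reagents that add atoms: lithium chloride, [Li+].[Cl-]
Why: Hydrochlorination of a 2-ynoate by conjugate addition of chloride and anti protonation should give the (Z)-3-chloro-2-enoate, placing chlorine on C11 with C12 and C9 trans; the unactivated silylalkyne should not react.

Step 8
Reactants: 11 chloroenoate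
Product: 12 (2Z,4R,5R)-5-[(tert-butyldimethylsilyl)oxy]-3-chloro-4-methyl-7-(trimethylsilyl)hept-2-en-6-yn-1-ol
Conditions: iBu2AlH (2.2 equiv), CH2Cl2, −78 °C; aq. potassium sodium tartrate
Reagents that add atoms: none
Why: 1,2-Reduction of an enoate by iBu2AlH should give the C9 allylic alcohol and leave the alkenyl chloride alone.

Step 9
Reactants: 12 allylic alcohol
Product: 13 9-O-PMB ether of 12
Conditions: NaH, 4-methoxybenzyl chloride, Bu4NI (cat.), THF/DMF, 0 °C → rt
Reagents that add atoms: 4-methoxybenzyl chloride, COc1ccc(CCl)cc1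
Why: Williamson etherification; the PMB ether masks O9 through the acetylide, hydrogenation and osmylation steps and is later cleaved oxidatively together with the O19 PMB ether.

Step 10
Reactants: 13 silylalkyne
Product: 14 tert-butyl{[(3R,4R,5Z)-5-chloro-7-[(4-methoxybenzyl)oxy]-4-methylhept-5-en-1-yn-3-yl]oxy}dimethylsilane (C9–C15 terminal alkyne)
Conditions: K2CO3 (cat.), MeOH, rt
Reagents that add atoms: none
Why: Methoxide-mediated protodesilylation of an alkynylsilane should free the C15 alkyne while both silyl and PMB ethers survive.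

Step 11
Reactants: 15 (E)-but-2-ene-1,4-diol
Product: 16 (E)-4-[(4-methoxybenzyl)oxy]but-2-en-1-ol
Conditions: NaH (1 equiv), 4-methoxybenzyl chloride (1 equiv), Bu4NI (cat.), THF/DMF, 0 °C; 15 in threefold excess
Reagents that add atoms: 4-methoxybenzyl chloride, COc1ccc(CCl)cc1
Why: Statistical Williamson mono-etherification of a symmetric diol used in excess should give mainly the mono-ether.

Step 12
Reactants: 16 allylic alcohol
Product: 17 [(2R,3R)-3-{[(4-methoxybenzyl)oxy]methyl}oxiran-2-yl]methanol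
Conditions: Ti(OiPr)4 (cat.), D-(−)-diisopropyl tartrate (cat.), tBuOOH, 4 Å molecular sieves, CH2Cl2, −20 °C
Reagents that add atoms: tert-butyl hydroperoxide, CC(C)(C)OO
Why: Sharpless asymmetric epoxidation; the D-tartrate catalyst should deliver oxygen to the face that gives the (2R,3R) epoxide, which fixes C17 and, after inversion, C18.

Step 13
Reactants: 17 epoxy alcohol
Product: 18 (2R,3S)-3-chloro-4-[(4-methoxybenzyl)oxy]butane-1,2-diol
Conditions: Ti(OiPr)4 (1.5 equiv), Et2NH2Cl, CH2Cl2, rt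
Reagents that add atoms: diethylammonium chloride, CC[NH2+]CC.[Cl-]
Why: Titanium-mediated opening of a 2,3-epoxy alcohol; chelation of the epoxy alkoxide to titanium should direct chloride to C3 (C18) with inversion, giving the 17,18-anti chlorohydrin.

Step 14
Reactants: 18 chlorodiol
Product: 19 (2R,3S)-3-chloro-2-hydroxy-4-[(4-methoxybenzyl)oxy]butyl 4-methylbenzenesulfonate
Conditions: TsCl, Et3N, Bu2SnO (cat.), CH2Cl2, 0 °C → rt
Reagents that add atoms: 4-methylbenzenesulfonyl chloride, Cc1ccc(cc1)S(Cl)(=O)=O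
Why: Tin-catalysed sulfonylation of a 1,2-diol is selective for the primary hydroxyl, and the amine base is too weak to close the chlorohydrin.

Step 15
Reactants: 19 hydroxy tosylate
Product: 20 (2R)-2-{(1S)-1-chloro-2-[(4-methoxybenzyl)oxy]ethyl}oxirane (C16–C19)
Conditions: K2CO3, MeOH, 0 °C
Reagents that add atoms: none
Why: Intramolecular Williamson closure; the C17 alkoxide should displace the primary tosylate much faster than the secondary chloride, so the terminal epoxide forms with C17 and C18 unchanged.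

Step 16
Reactants: 14 C9–C15 alkyne; 20 C16–C19 epoxide
Product: 22 C9–C19 alkynol (17-OH; C14≡C15), via lithium acetylide 21 (not isolated)
Conditions: nBuLi, THF, −78 °C; BF3·OEt2; then 20, −78 °C; NH4Cl quench at −78 °C
Reagents that add atoms: none
Why: Yamaguchi–Hirao alkynylation of an epoxide; the BF3-activated acetylide should attack the unsubstituted C16, as it does with epichlorohydrin, forming C15–C16, and the cold quench keeps the new chlorohydrin from closing.

Step 17
Reactants: 22 alkynol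
Product: 23 C9–C19 (14Z)-alkenol
Conditions: H2 (1 atm), Pd/CaCO3 poisoned with Pb(OAc)2 (Lindlar catalyst), quinoline, EtOAc, rt
Reagents that add atoms: none
Why: Lindlar semihydrogenation should give the Z C14=C15 alkene by syn hydrogen delivery without reducing the alkenyl or alkyl chloride or the PMB ethers.

Step 18
Reactants: 23 Z-alkene
Product: 24 C9–C19 14,15,17-triol
Conditions: K2OsO4·2H2O (cat.), NMO, acetone/H2O, 0 °C → rt
Reagents that add atoms: N-methylmorpholine N-oxide, C[N+]1([O-])CCOCC1; water, O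
Why: Upjohn dihydroxylation; syn addition to the Z alkene gives the 14,15-anti diol, and attack anti to the allylic C13 silyloxy group in the conformer of least allylic strain (Kishi's empirical rule) should give 13,14-anti, while the electron-poor chlorinated C10=C11 alkene should not compete.

Step 19
Reactants: 24 triol
Product: 25 C9–C19 13,14,15,17-tetrakis-O-TBS 9,19-bis-O-PMB ether
Conditions: TBSOTf (excess), 2,6-lutidine, CH2Cl2, 0 °C → rt
Reagents that add atoms: tert-butyldimethylsilyl trifluoromethanesulfonate, CC(C)(C)[Si](C)(C)OS(=O)(=O)C(F)(F)F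
Why: Exhaustive silylation with the silyl triflate is the usual way to cap contiguous secondary alcohols, and it removes the free O15 and O17 that could otherwise displace the C18 chloride.

Step 20
Reactants: 25 bis-PMB ether
Product: 26 C9–C19 9,19-diol
Conditions: DDQ (3 equiv), CH2Cl2/pH 7 buffer, 0 °C
Reagents that add atoms: none
Why: Oxidative PMB cleavage by DDQ should free both primary hydroxyls in one operation while silyl ethers and both chlorides are inert.

Step 21
Reactants: 26 diol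
Product: 27 C9–C19 (10Z)-enal with free 19-OH
Conditions: MnO2 (excess), CH2Cl2, rt
Reagents that add atoms: none
Why: MnO2 oxidises allylic alcohols only, so C9 should be taken to the enal while the saturated C19 alcohol is left.

Step 22
Reactants: 27 enal
Product: 28 C8–C19 (8E,10Z)-4-chloro-1-iododiene with free 19-OH
Conditions: CrCl2, CHI3, THF, 0 °C → rt, dark
Reagents that add atoms: iodoform, IC(I)I
Why: Takai iodo-olefination; addition of the geminal dichromium reagent to the aldehyde and anti elimination should give the E alkenyl iodide and tolerates the free hydroxyl and both chlorides.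

Step 23
Reactants: 28 iododienol
Product: 29 C8–C19 α-chloro aldehyde (C19 aldehyde)
Conditions: DMP, CH2Cl2, 0 °C; used at once
Reagents that add atoms: none
Why: Dess–Martin oxidation without base should give the α-chloro aldehyde without epimerising C18 or eliminating the β-silyloxy group.

Step 24
Reactants: 29 α-chloro aldehyde; 30 but-1-yne
Product: 33 C8–C23 iododiene with free 19-OH, via (E)-but-1-enylzirconocene chloride 31 (not isolated), via (E)-but-1-enyl(methyl)zinc 32 (not isolated)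
Conditions: Cp2Zr(H)Cl, 30, CH2Cl2, rt; Me2Zn, −65 °C; then 29, −65 → 0 °C
Reagents that add atoms: none
Why: Hydrozirconation of the alkyne, zirconium-to-zinc transmetalation and addition to the aldehyde; in the Cornforth arrangement (C–Cl opposed to C=O, attack past hydrogen) the E-alkenylzinc should give the 18,19-anti chlorohydrin (19S), a preference reinforced by the anti C17 silyloxy group, and the alkenyl iodide is inert without a transition-metal coupling catalyst.

Step 25
Reactants: 33 allylic alcohol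
Product: 34 C8–C23 (1E,3Z)-4-chloro-1-iododiene, 19-O-TES, 13,14,15,17-tetrakis-O-TBS
Conditions: TESCl, imidazole, CH2Cl2, 0 °C
Reagents that add atoms: chlorotriethylsilane, CC[Si](Cl)(CC)CC
Why: Silylation under weakly basic conditions; the TES ether can later be removed in the presence of the four TBS ethers.

Step 26
Reactants: 34 C8–C23 iododiene; 35 (E)-pent-2-en-4-yn-1-ol; 36 trimethylaluminium
Product: 38 C3–C23 (4E,6E,8E,10Z,20E)-tetraenol with the C6 methyl and free 3-OH, via dienylalane 37 (not isolated)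
Conditions: 35 (2 equiv), Me3Al (5 equiv), Cp2ZrCl2 (0.5 equiv), ClCH2CH2Cl, 0 °C → rt; volatiles removed in vacuo; THF, ZnCl2, 34 (1 equiv), Pd(PPh3)4 (5 mol %), rt; aq. potassium sodium tartrate
Reagents that add atoms: trimethylaluminium (36), C[Al](C)C
Why: Zirconium-catalysed methylalumination followed by Negishi alkenyl–alkenyl coupling, both known for enynols and alkenyl iodides: the methylzirconium species from Me3Al and Cp2ZrCl2 adds methyl and metal syn across the terminal C6≡C7 alkyne of the aluminium alkoxide of 35, methyl to the substituted C6 and aluminium to C7, so alane 37 already carries the 6E geometry. After excess Me3Al is removed, oxidative addition of the C8–I bond of 34 to zerovalent palladium, ZnCl2-assisted transfer of the C7 alkenyl group from aluminium to palladium and reductive elimination form C7–C8 with retention at both carbons. No ring is closed and no stereocentre is created; the existing alkenes and the seven stereocentres are not touched. The selectivities needed are the regiochemistry of methyl delivery, secured by the terminal alkyne, and C–I over C–Cl reactivity, secured by the much slower oxidative addition of the C11 alkenyl and C18 alkyl chlorides. The C3 hydroxyl is carried as its dimethylaluminium alkoxide and the silyl ethers are inert to the organometallics, so 38 should be released on work-up.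

Step 27
Reactants: 38 tetraenol
Product: 39 C3–C23 tetraenal
Conditions: MnO2, CH2Cl2, rt, dark
Reagents that add atoms: none
Why: MnO2 oxidation of the trienyl carbinol should give the conjugated aldehyde without affecting silyl ethers or chlorides.

Step 28
Reactants: 40 (1S)-cyclohex-3-ene-1-carboxylic acid
Product: 41 (1S,3R,4S)-3,4-dihydroxycyclohexane-1-carboxylic acid
Conditions: K2OsO4·2H2O (cat.), NMO, acetone/H2O, rt
Reagents that add atoms: N-methylmorpholine N-oxide, C[N+]1([O-])CCOCC1; water, O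
Why: Upjohn dihydroxylation gives the cis diol; attack anti to the carboxyl group is expected to be favoured only moderately, and the all-cis isomer is removed by chromatography after step 29.

Step 29
Reactants: 41 diol acid
Product: 42 prop-2-en-1-yl (1S,3R,4S)-3,4-dihydroxycyclohexane-1-carboxylate
Conditions: KHCO3, allyl bromide, DMF, rt
Reagents that add atoms: allyl bromide, C=CCBr
Why: Carboxylate alkylation under bicarbonate is selective for the acid over the hydroxyls; the allyl ester is installed after osmylation so that its alkene is never exposed to OsO4.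

Step 30
Reactants: 42 diol ester
Product: 43 prop-2-en-1-yl (1S,3R,4S)-4-[(tert-butyldimethylsilyl)oxy]-3-hydroxycyclohexane-1-carboxylate
Conditions: TBSCl (1.05 equiv), imidazole, DMF, −20 → 0 °C
Reagents that add atoms: tert-butylchlorodimethylsilane, CC(C)(C)[Si](C)(C)Cl
Why: Regioselective silylation; with the ester equatorial the 4′-OH is equatorial and the 3′-OH axial, so the bulky silyl chloride should take the equatorial 4′-OH first.

Step 31
Reactants: 43 mono-silyl ether; 44 (diethoxyphosphoryl)acetic acid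
Product: 45 prop-2-en-1-yl (1S,3R,4S)-4-[(tert-butyldimethylsilyl)oxy]-3-{[(diethoxyphosphoryl)acetyl]oxy}cyclohexane-1-carboxylate
Conditions: EDC·HCl, DMAP (cat.), CH2Cl2, 0 °C → rt
Reagents that add atoms: none
Why: Steglich esterification with the phosphonoacetic acid should acylate the remaining axial 3′-OH.

Step 32
Reactants: 39 tetraenal; 45 phosphonoacetate
Product: 47 (2E,4E,6E,8E,10Z,20E)-hexaenoate, 19-O-TES, allyl ester, via lithiated phosphonate 46 (not isolated)
Conditions: 45 (1.3 equiv), LiN(SiMe3)2 (1.2 equiv), THF, −78 °C; then 39, −78 → 0 °C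
Reagents that add atoms: none
Why: Horner–Wadsworth–Emmons olefination of a conjugated aldehyde with a stabilised phosphonoacetate anion should form the E C2=C3 alkene; no free base remains to attack the esters.

Step 33
Reactants: 47 TES ether
Product: 48 19-hydroxy hexaenoate
Conditions: HF·pyridine, excess pyridine, THF, 0 °C
Reagents that add atoms: none
Why: Buffered HF·pyridine should cleave the secondary TES ether selectively while the five more hindered TBS ethers remain.

Step 34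
Reactants: 48 C19 alcohol
Product: 50 19-O-carbamoyl hexaenoate (allyl ester, five TBS ethers), via N-trichloroacetyl carbamate 49 (not isolated)
Conditions: Cl3CC(O)NCO, CH2Cl2, 0 °C; then neutral Al2O3, rt
Reagents that add atoms: trichloroacetyl isocyanate, O=C=NC(=O)C(Cl)(Cl)Cl
Why: Carbamoylation with the acyl isocyanate followed by neutral hydrolysis of the trichloroacetyl group on alumina installs the primary carbamate without base, so the carbamate nitrogen cannot displace the neighbouring C18 chloride.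

Step 35
Reactants: 50 allyl ester
Product: 51 1′-carboxylic acid (19-carbamate, five TBS ethers)
Conditions: Pd(PPh3)4 (5 mol %), morpholine, THF, 0 °C, dark
Reagents that add atoms: none
Why: Palladium-catalysed deallylation (allyl transfer to the amine through a π-allyl complex); the unhindered primary allyl ester should ionise far faster than the hindered secondary C19 allylic carbamate flanked by the C18 chloride and silyl ethers.

Step 36
Reactants: 51 penta-TBS acid
Product: 52 target compound CNP0164989.3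
Conditions: HF·pyridine, pyridine, THF, 0 °C → rt, dark
Reagents that add atoms: none
Why: Global desilylation under acidic fluoride conditions removes the five TBS ethers without generating alkoxides that could close onto C18, and should leave the hexaenoate, the carbamate and both chlorides intact.

**Compound list**

1 | (4R)-4-benzyl-3-propanoyl-1,3-oxazolidin-2-one | CCC(=O)N1[C@H](Cc2ccccc2)COC1=O | starting material
2 | 3-(trimethylsilyl)prop-2-ynal | C[Si](C)(C)C#CC=O | starting material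
3 | dibutylboron Z-enolate of 1 | C/C=C(\OB(CCCC)CCCC)N1[C@H](Cc2ccccc2)COC1=O | intermediate
4 | (4R)-4-benzyl-3-[(2R,3R)-3-hydroxy-2-methyl-5-(trimethylsilyl)pent-4-ynoyl]-1,3-oxazolidin-2-one | C[Si](C)(C)C#C[C@H](O)[C@@H](C)C(=O)N1[C@H](Cc2ccccc2)COC1=O | intermediate
5 | (4R)-4-benzyl-3-[(2R,3R)-3-[(tert-butyldimethylsilyl)oxy]-2-methyl-5-(trimethylsilyl)pent-4-ynoyl]-1,3-oxazolidin-2-one | C[Si](C)(C)C#C[C@H](O[Si](C)(C)C(C)(C)C)[C@@H](C)C(=O)N1[C@H](Cc2ccccc2)COC1=O | intermediate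
6 | (2S,3R)-3-[(tert-butyldimethylsilyl)oxy]-2-methyl-5-(trimethylsilyl)pent-4-yn-1-ol | C[Si](C)(C)C#C[C@H](O[Si](C)(C)C(C)(C)C)[C@@H](C)CO | intermediate
7 | (2R,3R)-3-[(tert-butyldimethylsilyl)oxy]-2-methyl-5-(trimethylsilyl)pent-4-ynal | C[Si](C)(C)C#C[C@H](O[Si](C)(C)C(C)(C)C)[C@@H](C)C=O | intermediate
8 | tert-butyl{[(3R,4S)-6,6-dibromo-4-methyl-1-(trimethylsilyl)hex-5-en-1-yn-3-yl]oxy}dimethylsilane | C[Si](C)(C)C#C[C@H](O[Si](C)(C)C(C)(C)C)[C@@H](C)C=C(Br)Br | intermediate
9 | lithium acetylide from 8 (C10-lithiated C10≡C11 alkyne) | C[Si](C)(C)C#C[C@H](O[Si](C)(C)C(C)(C)C)[C@@H](C)C#C[Li] | intermediate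
10 | methyl (4S,5R)-5-[(tert-butyldimethylsilyl)oxy]-4-methyl-7-(trimethylsilyl)hepta-2,6-diynoate | C[Si](C)(C)C#C[C@H](O[Si](C)(C)C(C)(C)C)[C@@H](C)C#CC(=O)OC | intermediate
11 | methyl (2Z,4R,5R)-5-[(tert-butyldimethylsilyl)oxy]-3-chloro-4-methyl-7-(trimethylsilyl)hept-2-en-6-ynoate | C[Si](C)(C)C#C[C@H](O[Si](C)(C)C(C)(C)C)[C@@H](C)/C(Cl)=C/C(=O)OC | intermediate
12 | (2Z,4R,5R)-5-[(tert-butyldimethylsilyl)oxy]-3-chloro-4-methyl-7-(trimethylsilyl)hept-2-en-6-yn-1-ol | C[Si](C)(C)C#C[C@H](O[Si](C)(C)C(C)(C)C)[C@@H](C)/C(Cl)=C/CO | intermediate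
13 | tert-butyl{[(3R,4R,5Z)-5-chloro-7-[(4-methoxybenzyl)oxy]-4-methyl-1-(trimethylsilyl)hept-5-en-1-yn-3-yl]oxy}dimethylsilane | C[Si](C)(C)C#C[C@H](O[Si](C)(C)C(C)(C)C)[C@@H](C)/C(Cl)=C/COCc1ccc(OC)cc1 | intermediate
14 | tert-butyl{[(3R,4R,5Z)-5-chloro-7-[(4-methoxybenzyl)oxy]-4-methylhept-5-en-1-yn-3-yl]oxy}dimethylsilane | C#C[C@H](O[Si](C)(C)C(C)(C)C)[C@@H](C)/C(Cl)=C/COCc1ccc(OC)cc1 | intermediate
15 | (E)-but-2-ene-1,4-diol | OC/C=C/CO | starting material
16 | (E)-4-[(4-methoxybenzyl)oxy]but-2-en-1-ol | OC/C=C/COCc1ccc(OC)cc1 | intermediate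
17 | [(2R,3R)-3-{[(4-methoxybenzyl)oxy]methyl}oxiran-2-yl]methanol | OC[C@H]1O[C@@H]1COCc2ccc(OC)cc2 | intermediate
18 | (2R,3S)-3-chloro-4-[(4-methoxybenzyl)oxy]butane-1,2-diol | COc1ccc(COC[C@H](Cl)[C@H](O)CO)cc1 | intermediate
19 | (2R,3S)-3-chloro-2-hydroxy-4-[(4-methoxybenzyl)oxy]butyl 4-methylbenzenesulfonate | COc1ccc(COC[C@H](Cl)[C@H](O)COS(=O)(=O)c2ccc(C)cc2)cc1 | intermediate
20 | (2R)-2-{(1S)-1-chloro-2-[(4-methoxybenzyl)oxy]ethyl}oxirane | COc1ccc(COC[C@H](Cl)[C@H]2CO2)cc1 | intermediate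
21 | lithium acetylide of 14 (C15-lithiated) | [Li]C#C[C@H](O[Si](C)(C)C(C)(C)C)[C@@H](C)/C(Cl)=C/COCc1ccc(OC)cc1 | intermediate
22 | C9–C19 alkynol: 9,19-di-O-PMB, 13-O-TBS, 17-OH, 11,18-dichloro, 12-methyl, C14≡C15, C10=C11 Z; 12R,13R,17R,18S | COc1ccc(COC[C@H](Cl)[C@H](O)CC#C[C@H](O[Si](C)(C)C(C)(C)C)[C@@H](C)/C(Cl)=C/COCc2ccc(OC)cc2)cc1 | intermediate
23 | C9–C19 alkenol: as 22 with a Z C14=C15 alkene; 10Z,14Z; 12R,13S,17R,18S | COc1ccc(COC[C@H](Cl)[C@H](O)C/C=C\[C@H](O[Si](C)(C)C(C)(C)C)[C@@H](C)/C(Cl)=C/COCc2ccc(OC)cc2)cc1 | intermediate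
24 | C9–C19 14,15,17-triol: 9,19-di-O-PMB, 13-O-TBS, 11,18-dichloro, 12-methyl; 10Z; 12R,13R,14S,15S,17R,18S | COc1ccc(COC[C@H](Cl)[C@H](O)C[C@H](O)[C@H](O)[C@H](O[Si](C)(C)C(C)(C)C)[C@@H](C)/C(Cl)=C/COCc2ccc(OC)cc2)cc1 | intermediate
25 | C9–C19 13,14,15,17-tetrakis-O-TBS 9,19-di-O-PMB ether; 10Z; 12R,13R,14S,15S,17R,18S | COc1ccc(COC[C@H](Cl)[C@H](O[Si](C)(C)C(C)(C)C)C[C@H](O[Si](C)(C)C(C)(C)C)[C@H](O[Si](C)(C)C(C)(C)C)[C@H](O[Si](C)(C)C(C)(C)C)[C@@H](C)/C(Cl)=C/COCc2ccc(OC)cc2)cc1 | intermediate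
26 | C9–C19 9,19-diol, 13,14,15,17-tetrakis-O-TBS; 10Z; 12R,13R,14S,15S,17R,18S | OC[C@H](Cl)[C@H](O[Si](C)(C)C(C)(C)C)C[C@H](O[Si](C)(C)C(C)(C)C)[C@H](O[Si](C)(C)C(C)(C)C)[C@H](O[Si](C)(C)C(C)(C)C)[C@@H](C)/C(Cl)=C/CO | intermediate
27 | C9–C19 (10Z)-3-chloroenal (C9 aldehyde) with 19-OH, tetrakis-O-TBS; 12R,13R,14S,15S,17R,18S | OC[C@H](Cl)[C@H](O[Si](C)(C)C(C)(C)C)C[C@H](O[Si](C)(C)C(C)(C)C)[C@H](O[Si](C)(C)C(C)(C)C)[C@H](O[Si](C)(C)C(C)(C)C)[C@@H](C)/C(Cl)=C/C=O | intermediate
28 | C8–C19 (8E,10Z)-11-chloro-8-iododiene with 19-OH, tetrakis-O-TBS; 12R,13R,14S,15S,17R,18S | OC[C@H](Cl)[C@H](O[Si](C)(C)C(C)(C)C)C[C@H](O[Si](C)(C)C(C)(C)C)[C@H](O[Si](C)(C)C(C)(C)C)[C@H](O[Si](C)(C)C(C)(C)C)[C@@H](C)/C(Cl)=C/C=C/I | intermediate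
29 | C8–C19 α-chloro aldehyde (C19 aldehyde), tetrakis-O-TBS; 8E,10Z; 12R,13R,14S,15S,17R,18R | O=C[C@H](Cl)[C@H](O[Si](C)(C)C(C)(C)C)C[C@H](O[Si](C)(C)C(C)(C)C)[C@H](O[Si](C)(C)C(C)(C)C)[C@H](O[Si](C)(C)C(C)(C)C)[C@@H](C)/C(Cl)=C/C=C/I | intermediate
30 | but-1-yne | CCC#C | starting material
31 | (E)-but-1-enylzirconocene chloride | CC/C=C/[Zr](Cl)(C1C=CC=C1)C1C=CC=C1 | intermediate
32 | (E)-but-1-enyl(methyl)zinc | CC/C=C/[Zn]C | intermediate
33 | C8–C23 iododiene with 19-OH, tetrakis-O-TBS; 8E,10Z,20E; 12R,13R,14S,15S,17R,18S,19S | CC/C=C/[C@H](O)[C@H](Cl)[C@H](O[Si](C)(C)C(C)(C)C)C[C@H](O[Si](C)(C)C(C)(C)C)[C@H](O[Si](C)(C)C(C)(C)C)[C@H](O[Si](C)(C)C(C)(C)C)[C@@H](C)/C(Cl)=C/C=C/I | intermediate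
34 | C8–C23 (1E,3Z)-4-chloro-1-iododiene, 19-O-TES, 13,14,15,17-tetrakis-O-TBS; 8E,10Z,20E; 12R,13R,14S,15S,17R,18R,19S | CC/C=C/[C@H](O[Si](CC)(CC)CC)[C@H](Cl)[C@H](O[Si](C)(C)C(C)(C)C)C[C@H](O[Si](C)(C)C(C)(C)C)[C@H](O[Si](C)(C)C(C)(C)C)[C@H](O[Si](C)(C)C(C)(C)C)[C@@H](C)/C(Cl)=C/C=C/I | intermediate
35 | (E)-pent-2-en-4-yn-1-ol | C#C/C=C/CO | starting material
36 | trimethylaluminium | C[Al](C)C | starting material
37 | dimethyl[(1E,3E)-5-(dimethylaluminiooxy)-2-methylpenta-1,3-dienyl]alane | C[Al](C)/C=C(C)/C=C/CO[Al](C)C | intermediate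
38 | C3–C23 tetraenol, 6-methyl, 3-OH, 19-O-TES, tetrakis-O-TBS; 4E,6E,8E,10Z,20E; 12R,13R,14S,15S,17R,18R,19S | CC/C=C/[C@H](O[Si](CC)(CC)CC)[C@H](Cl)[C@H](O[Si](C)(C)C(C)(C)C)C[C@H](O[Si](C)(C)C(C)(C)C)[C@H](O[Si](C)(C)C(C)(C)C)[C@H](O[Si](C)(C)C(C)(C)C)[C@@H](C)/C(Cl)=C/C=C/C=C(C)/C=C/CO | intermediate
39 | C3–C23 tetraenal (C3 aldehyde), otherwise as 38 | CC/C=C/[C@H](O[Si](CC)(CC)CC)[C@H](Cl)[C@H](O[Si](C)(C)C(C)(C)C)C[C@H](O[Si](C)(C)C(C)(C)C)[C@H](O[Si](C)(C)C(C)(C)C)[C@H](O[Si](C)(C)C(C)(C)C)[C@@H](C)/C(Cl)=C/C=C/C=C(C)/C=C/C=O | intermediate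
40 | (1S)-cyclohex-3-ene-1-carboxylic acid | C1=CC[C@@H](C(=O)O)CC1 | starting material
41 | (1S,3R,4S)-3,4-dihydroxycyclohexane-1-carboxylic acid | O[C@@H]1C[C@@H](C(=O)O)CC[C@@H]1O | intermediate
42 | prop-2-en-1-yl (1S,3R,4S)-3,4-dihydroxycyclohexane-1-carboxylate | O[C@@H]1C[C@@H](C(=O)OCC=C)CC[C@@H]1O | intermediate
43 | prop-2-en-1-yl (1S,3R,4S)-4-[(tert-butyldimethylsilyl)oxy]-3-hydroxycyclohexane-1-carboxylate | O[C@@H]1C[C@@H](C(=O)OCC=C)CC[C@@H]1O[Si](C)(C)C(C)(C)C | intermediate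
44 | (diethoxyphosphoryl)acetic acid | CCOP(=O)(OCC)CC(=O)O | starting material
45 | prop-2-en-1-yl (1S,3R,4S)-4-[(tert-butyldimethylsilyl)oxy]-3-{[(diethoxyphosphoryl)acetyl]oxy}cyclohexane-1-carboxylate | CCOP(=O)(OCC)CC(=O)O[C@@H]1C[C@@H](C(=O)OCC=C)CC[C@@H]1O[Si](C)(C)C(C)(C)C | intermediate
46 | lithium salt of 45 (phosphonate-stabilised carbanion) | [Li+].CCOP(=O)(OCC)[CH-]C(=O)O[C@@H]1C[C@@H](C(=O)OCC=C)CC[C@@H]1O[Si](C)(C)C(C)(C)C | intermediate
47 | hexaenoate of the 3′-O: 19-O-TES, 13,14,15,17,4′-pentakis-O-TBS, allyl ester; 2E,4E,6E,8E,10Z,20E; 12R,13R,14S,15S,17R,18R,19S; 1′S,3′R,4′S | CC/C=C/[C@H](O[Si](CC)(CC)CC)[C@H](Cl)[C@H](O[Si](C)(C)C(C)(C)C)C[C@H](O[Si](C)(C)C(C)(C)C)[C@H](O[Si](C)(C)C(C)(C)C)[C@H](O[Si](C)(C)C(C)(C)C)[C@@H](C)/C(Cl)=C/C=C/C=C(C)/C=C/C=C/C(=O)O[C@@H]1C[C@@H](C(=O)OCC=C)CC[C@@H]1O[Si](C)(C)C(C)(C)C | intermediate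
48 | as 47 with free 19-OH; 18S,19S | CC/C=C/[C@H](O)[C@H](Cl)[C@H](O[Si](C)(C)C(C)(C)C)C[C@H](O[Si](C)(C)C(C)(C)C)[C@H](O[Si](C)(C)C(C)(C)C)[C@H](O[Si](C)(C)C(C)(C)C)[C@@H](C)/C(Cl)=C/C=C/C=C(C)/C=C/C=C/C(=O)O[C@@H]1C[C@@H](C(=O)OCC=C)CC[C@@H]1O[Si](C)(C)C(C)(C)C | intermediate
49 | as 48 with 19-O-[(trichloroacetyl)carbamoyl]; 18S,19S | CC/C=C/[C@H](OC(=O)NC(=O)C(Cl)(Cl)Cl)[C@H](Cl)[C@H](O[Si](C)(C)C(C)(C)C)C[C@H](O[Si](C)(C)C(C)(C)C)[C@H](O[Si](C)(C)C(C)(C)C)[C@H](O[Si](C)(C)C(C)(C)C)[C@@H](C)/C(Cl)=C/C=C/C=C(C)/C=C/C=C/C(=O)O[C@@H]1C[C@@H](C(=O)OCC=C)CC[C@@H]1O[Si](C)(C)C(C)(C)C | intermediate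
50 | 19-O-carbamoyl hexaenoate, pentakis-O-TBS, allyl ester; 18S,19S | CC/C=C/[C@H](OC(N)=O)[C@H](Cl)[C@H](O[Si](C)(C)C(C)(C)C)C[C@H](O[Si](C)(C)C(C)(C)C)[C@H](O[Si](C)(C)C(C)(C)C)[C@H](O[Si](C)(C)C(C)(C)C)[C@@H](C)/C(Cl)=C/C=C/C=C(C)/C=C/C=C/C(=O)O[C@@H]1C[C@@H](C(=O)OCC=C)CC[C@@H]1O[Si](C)(C)C(C)(C)C | intermediate
51 | as 50 with free 1′-carboxylic acid | CC/C=C/[C@H](OC(N)=O)[C@H](Cl)[C@H](O[Si](C)(C)C(C)(C)C)C[C@H](O[Si](C)(C)C(C)(C)C)[C@H](O[Si](C)(C)C(C)(C)C)[C@H](O[Si](C)(C)C(C)(C)C)[C@@H](C)/C(Cl)=C/C=C/C=C(C)/C=C/C=C/C(=O)O[C@@H]1C[C@@H](C(=O)O)CC[C@@H]1O[Si](C)(C)C(C)(C)C | intermediate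
52 | CNP0164989.3: (1S,3R,4S)-3-{[(2E,4E,6E,8E,10Z,12R,13R,14S,15S,17R,18R,19S,20E)-19-(carbamoyloxy)-11,18-dichloro-13,14,15,17-tetrahydroxy-6,12-dimethyltricosa-2,4,6,8,10,20-hexaenoyl]oxy}-4-hydroxycyclohexane-1-carboxylic acid | CC/C=C/[C@H](OC(N)=O)[C@H](Cl)[C@H](O)C[C@H](O)[C@H](O)[C@H](O)[C@@H](C)/C(Cl)=C/C=C/C=C(C)/C=C/C=C/C(=O)O[C@@H]1C[C@@H](C(=O)O)CC[C@@H]1O | target

**Count**
- Total steps: 36.
- Longest linear sequence: 27 steps (1–10, 16–27, 32–36).

**Steps most likely to fail**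

1. Step 7. Chloride addition to the α-branched ynoate may be slow, and prolonged heating in acetic acid may strip the C13 silyl ether or erode the Z geometry. The fallback sets out from 10: stannylcupration under equilibrating conditions (Me3Sn(PhS)CuLi, THF, −48 °C, then MeOH) should give the thermodynamic adduct with tin cis to the ester, methyl (2Z,4R,5R)-5-[(tert-butyldimethylsilyl)oxy]-4-methyl-3-(trimethylstannyl)-7-(trimethylsilyl)hept-2-en-6-ynoate F1. Chlorodestannylation with CuCl2 in THF at room temperature then replaces tin by chlorine with retention and comes back at 11.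

2. Step 13. Chloride may attack C2 (C17) in competition with C3 (C18), because the ether oxygen on C4 deactivates C3 towards substitution; this would give the regioisomeric chlorohydrin. The fallback sets out from 17 and makes the question moot by symmetry. DDQ removal of the PMB group gives the twofold-symmetric [(2R,3R)-oxirane-2,3-diyl]dimethanol F2, whose two epoxide carbons are equivalent, so the same Ti(OiPr)4/Et2NH2Cl opening can give only (2R,3S)-3-chlorobutane-1,2,4-triol F3. Acetonide formation on the 1,2-diol (2,2-dimethoxypropane, TsOH cat.) gives (2S)-2-chloro-2-[(4R)-2,2-dimethyl-1,3-dioxolan-4-yl]ethan-1-ol F4. Etherification with 4-methoxybenzyl trichloroacetimidate and catalytic acid gives (4R)-4-{(1S)-1-chloro-2-[(4-methoxybenzyl)oxy]ethyl}-2,2-dimethyl-1,3-dioxolane F5, and aqueous acetic acid removes the acetonide and comes back at 18.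

3. Step 26. Residual methylaluminium species may transfer methyl instead of the dienyl group to palladium, the alane may be protonated before coupling, or the Lewis-acidic mixture may damage the allylic C19 silyl ether. The fallback separates the two bond formations and reverses the polarity at C7/C8. From 35, the same methylalumination is quenched with iodine to give (2E,4E)-5-iodo-4-methylpenta-2,4-dien-1-ol F6. From 34, Miyaura borylation (bis(pinacolato)diboron, PdCl2(PPh3)2, KOPh, toluene, 50 °C) gives the C8 pinacol boronate of the chlorodiene, 2-[(1E,3Z)-4-chloro-dienyl]-4,4,5,5-tetramethyl-1,3,2-dioxaborolane carrying the C12–C23 chain of 34, F7. Suzuki coupling of F7 with F6 (Pd(PPh3)4, TlOEt, THF/H2O, rt) then forms C7–C8 and comes back at 38.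

**Further compounds**

F1 | step 7 | methyl (2Z,4R,5R)-5-[(tert-butyldimethylsilyl)oxy]-4-methyl-3-(trimethylstannyl)-7-(trimethylsilyl)hept-2-en-6-ynoate | C[Si](C)(C)C#C[C@H](O[Si](C)(C)C(C)(C)C)[C@@H](C)/C([Sn](C)(C)C)=C/C(=O)OC
F2 | step 13 | [(2R,3R)-oxirane-2,3-diyl]dimethanol | OC[C@H]1O[C@@H]1CO
F3 | step 13 | (2R,3S)-3-chlorobutane-1,2,4-triol | OC[C@H](Cl)[C@H](O)CO
F4 | step 13 | (2S)-2-chloro-2-[(4R)-2,2-dimethyl-1,3-dioxolan-4-yl]ethan-1-ol | OC[C@H](Cl)[C@H]1COC(C)(C)O1
F5 | step 13 | (4R)-4-{(1S)-1-chloro-2-[(4-methoxybenzyl)oxy]ethyl}-2,2-dimethyl-1,3-dioxolane | COc1ccc(COC[C@H](Cl)[C@H]2COC(C)(C)O2)cc1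
F6 | step 26 | (2E,4E)-5-iodo-4-methylpenta-2,4-dien-1-ol | I/C=C(C)/C=C/CO
F7 | step 26 | C8–C23 (8E,10Z)-dienyl pinacol boronate, 19-O-TES, 13,14,15,17-tetrakis-O-TBS (boron in place of the iodine of 34) | CC/C=C/[C@H](O[Si](CC)(CC)CC)[C@H](Cl)[C@H](O[Si](C)(C)C(C)(C)C)C[C@H](O[Si](C)(C)C(C)(C)C)[C@H](O[Si](C)(C)C(C)(C)C)[C@H](O[Si](C)(C)C(C)(C)C)[C@@H](C)/C(Cl)=C/C=C/B1OC(C)(C)C(C)(C)O1
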